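(The runs were generated by integration with made-up constants; the scatter is artificial.)

5.52 mM of ring is the mean of the teal and the red readings at 20 min, which are 5.54 mM and 5.49 mM, although the red charge is 2.81 times the teal one. Extra solid therefore buys no extra ring in these two runs, and the teal run is still climbing steadily at the end, at 0.311 mM/min. Call C, the ring in mM reached at this time by a flask that still holds undissolved solid, the ceiling; the steady climb is a pseudo-zero-order stretch.

| flask | solid substrate | remark | time |
|---|---|---|---|
| blue | 6.5 mM | run made earlier |  |
| teal | 21 mM | run made earlier |  |
| red | 59 mM | run made earlier |  |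
| dawn | 60 mM |  | 20 min |
| summer | 5.0 mM |  | 20 min |
| dusk | 80 mM |  | 20 min |
| noon | 30 mM |  | 20 min |
| autumn | 20 mM |  | 20 min |
| winter | 10 mM |  | 20 min |

- blue (time / min: ring / %): 1.50: 1.6; 3.00: 5.6; 6.00: 17.1; 10.0: 29.9; 20.0: 48.2
- teal (time / min: ring / %): 4.00: 2.3; 8.00: 8.2; 12.0: 14.3; 15.0: 19.0; 20.0: 26.4
- red (time / min: ring / %): 2.00: 0.4; 5.00: 1.9; 10.0: 3.9; 15.0: 6.3; 20.0: 9.3

(scatter of a reading: 0.3 percentage points)

- given per volume of solution although it is solid: solid substrate
- at the start none of the solid substrate is in solution
- what has only dissolved of solid substrate counts as not reacted

* the flasks by amount of ring, in percent of the solid substrate charged, highest first, at 20 min (dawn / summer / dusk / noon / autumn / winter)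
* the amount of ring, in percent of the solid substrate charged of the flask you put first, at 20 min
* the amount of ring, in percent of the solid substrate charged of the flask you put last, at 20 min

In percent of the charge, the ceiling gives C divided by the charge. On logarithmic axes that is a straight line of slope minus one, so a charge multiplied by some factor has its percent divided by the same factor. Dusk then gets 6.89 %, dawn 9.19 %, noon 18.4 % and autumn 27.6 %.

The objection comes from the blue run, which holds 3.13 mM of ring, less than C. The ceiling also exceeds summer's charge of 5.0 mM, so it cannot hold for summer. A better estimate for the small charges is the straight line through blue and teal on the same axes, of slope minus 0.513. It gives winter 38.6 % and summer 55.1 %. A doubt remains, because summer lies beyond the measured range and winter may sit above the line, towards its ceiling value of 55.2 %. This reckoning still commits to summer first and dusk last.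

The forecast differs in first place: winter > summer > autumn > noon > dawn > dusk, with 50 % (45 % to 55 %) and 7.1 % (6.5 % to 7.7 %). Its winter is “saturated until about 13 min, then decays”.

The flasks give summer > winter > autumn > noon > dawn > dusk, with 50.8 % for summer and 6.96 % for dusk. At 20.0 min, open dimer, each counted as two, stands at 21.4 % in winter, more than the 14.0 % in summer, while winter's ring is 43.9 %. The ceiling gives dusk 6.89 %; dusk still holds 79.6 % as solid.

    starting material → ring (k = 9.44 × 10⁻⁴ /s)
    2 starting material ⇌ open dimer (K = 120 /M, k = 0.0576 /M/s)
    ring ⇌ isomer of the product (K = 0.140, k = 7.01 × 10⁻⁴ /s)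
    solid substrate ⇌ starting material, rate k4*(cs4 - [starting material]) while solid is left; crystals form when [starting material] > cs4 (solubility = 9.20 mM, k = 0.00364 /s)

A neighbour of dusk charged with 200 mM gets 2.76 % from the ceiling. The computed flask gives 2.78 %, with 91.8 % still solid.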